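The numbers were set for the occasion; no experiment stands behind them.

I must choose the next charge of Z.

    Z → L (k1 = 1.8 × 10⁻⁴ s⁻¹)
    J → D (k2 = 1.3 × 10⁻⁵ s⁻¹)
    L + D → L.D (k3 = 9.2 × 10⁻⁵ M⁻¹ s⁻¹)
    2 L → L2 (k4 = 5.8 × 10⁻⁶ M⁻¹ s⁻¹)
    Z + D → Z.D (k5 = 1.2 × 10⁻⁴ M⁻¹ s⁻¹)

| flask | Z | J | time | remark |
|---|---|---|---|---|
| dawn | 0.020 M (in portions, 4) | 0.700 equiv | 5.0 d | the portions of Z follow each other after 4.0 h, the first at the start |
| noon | 0.040 M (in portions, 4) | 0.700 equiv | 5.0 d | the portions of Z follow each other after 4.0 h, the first at the start |
| spring | 0.080 M (in portions, 4) | 0.700 equiv | 5.0 d | the portions of Z follow each other after 4.0 h, the first at the start |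
| midnight | 0.15 M (in portions, 4) | 0.700 equiv | 5.0 d | the portions of Z follow each other after 4.0 h, the first at the start |
| summer | 0.30 M (in portions, 4) | 0.700 equiv | 5.0 d | the portions of Z follow each other after 4.0 h, the first at the start |

- percent here means Z units held: one L2 counts as two
- for a step with 2 of a species take k times the square, and two of it per event
- "hardly changes" means that all values lie within two and a half points (for a concentration: within two and a half percent of the largest)
- run time (dawn): 5.0 d

- share of L.D in all that became L.D or L2 or Z.D for dawn, noon, spring, midnight, summer, in this order
- the shape of the row from first to last (rises all the way / hardly changes / rises, then falls / falls all the way / falls, then rises)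

The choice hangs on how L divides. At any moment L goes to L.D and to L2, counted in Z units, in the ratio k·cD/cL. I call this ratio the split, and k is the selectivity factor, the constant of the step to L.D divided by two times the constant of the step to L2, which is 7.93. At fixed equivalents, cD and cL both grow with the charge, so the charge cancels from the split wherever the percentages are the same. With the whole 0.700 equiv of D standing beside the whole of L, the split is 5.55, which gives a share of 84.7% if I leave Z.D aside. I use that figure as my mark.

The charge can therefore act through timing. The J half-life is 0.62 d. At dawn, a yardstick life 1/(k·c) for L meeting D, with k now the constant of the step to L.D and c the whole charge rather than the smaller amount of D, is 6.29 d. That is longer than the J half-life, so in the dawn flask D is made before much L meets it. In the summer flask the same life is 0.419 d, shorter than the J half-life, so L.D forms while D is still coming and cD/cL is low. I therefore expect the row to fall from below the mark. But the dawn life is also longer than the run, while the summer life is shorter, so the choice lies between a better share and more L.D in hand. My reckoning gives a mark and a direction, not a row.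

The forecast gives 81%, 80%, 77%, 74% and 70%, a row that falls all the way, on the ground that “L is high early, when D is still scarce”.

The simulation gives 81.2%, 80.0%, 78.0%, 75.3% and 71.4%, a row that falls all the way. In the dawn flask the split is 3.5 at 0.339 d and, as the selectivity factor times cD/cL at that time, 5.03 at 5.00 d, while in the summer flask it is 3.22 at 5.00 d, lower than at dawn. The row hides what stands at that time: the dawn flask holds L.D 27.8% with L 65.8% unreacted, and the summer flask holds L.D 61.0% with L 14.5%.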